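**Plan**

- Retrosynthesis: the furanone is opened at C3–C2(=O) and at C5H2–O1, which removes CO2. The ring's C3(H)=C4–C5H2 unit then becomes a (Z)-1-iodo-3-chloro-2-substituted propene, a cis-held vinyl anion/allyl cation pair, and CO2 supplies C2 and O1.
- Further cuts: the E-trisubstituted C3′=C4′ olefin (Wittig, aldehyde 20 + α-homofarnesyl ylide 9), then the carbinol C1′–C4 bond (β-iodo Morita–Baylis–Hillman coupling of aldehyde 10 with ethyl propiolate and TMSI).
- Forward: farnesol → homofarnesyl iodide → ylide 9 (steps 1–5); 10 + 11 → Z-β-iodo adduct 14 → iodo/chloro aldehyde 20 (steps 6–11); Wittig joins the chain (12); reduction and silylation (13, 14); the furanone, the only ring, is closed in step 15; desilylation (16).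
- Stereochemistry: C1′ (R) from the catalyst-controlled step 6; the Z vinyl iodide from the same step, retained through I/Li exchange; the 3′E olefin from the stabilised Wittig reaction; the 7′E and 11′E olefins from (2E,6E)-farnesol.

Key step: step 15

Remark: the oxazaborolidinium catalyst of step 6 is used as the antipode that directs attack to the Si face of aldehyde 10, which corresponds to the (R)-carbinol; the assignment should be confirmed on 14.

**Step 1**
Reactants: 1 (2E,6E)-farnesol
Product: 2 (2E,6E)-farnesal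
Conditions: activated MnO2, CH2Cl2, rt
Reagents that add atoms: none
Why: Activated MnO2 oxidises only the allylic alcohol and should leave the 2E geometry intact (allylic oxidation).

**Step 2**
Reactants: 2 (2E,6E)-farnesal
Product: 3 (3E,7E)-4,8,12-trimethyltrideca-1,3,7,11-tetraene
Conditions: Ph3PCH3Br, n-BuLi, THF, 0 °C to rt
Reagents that add atoms: methylenetriphenylphosphorane, C=P(c1ccccc1)(c1ccccc1)c1ccccc1 (made in the flask from methyltriphenylphosphonium bromide and n-BuLi)
Why: Wittig methylenation of the enal adds the one carbon needed for the homofarnesyl chain without touching the existing olefins.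

**Step 3**
Reactants: 3 (3E,7E)-4,8,12-trimethyltrideca-1,3,7,11-tetraene
Product: 5 (3E,7E)-4,8,12-trimethyltrideca-3,7,11-trien-1-ol (homofarnesol), via borane adduct 4 (not isolated)
Conditions: 9-BBN, THF, 0 °C to rt; then NaOH, H2O2, 0 °C
Reagents that add atoms: hydrogen peroxide, OO; 9-borabicyclo[3.3.1]nonane, [H]B1C2CCCC1CCC2 (boron stays only in 4)
Why: 9-BBN should add anti-Markovnikov to the terminal monosubstituted double bond only, leaving the trisubstituted olefins, and oxidation gives the primary alcohol (hydroboration–oxidation).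

**Step 4**
Reactants: 5 homofarnesol
Product: 6 (3E,7E)-1-iodo-4,8,12-trimethyltrideca-3,7,11-triene (homofarnesyl iodide)
Conditions: PPh3, I2, imidazole, CH2Cl2, 0 °C
Reagents that add atoms: iodine, II
Why: Appel-type iodination converts the primary alcohol to the iodide under neutral conditions that do not isomerise the olefins.

**Step 5**
Reactants: 6 homofarnesyl iodide; 7 ethyl (triphenylphosphoranylidene)acetate
Product: 9 ethyl (5E,9E)-6,10,14-trimethyl-2-(triphenylphosphoranylidene)pentadeca-5,9,13-trienoate, via phosphonium iodide 8 (not isolated)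
Conditions: MeCN, reflux; then 2 M NaOH, CH2Cl2, rt
Reagents that add atoms: none
Why: SN2 C-alkylation of the stabilised ylide by the primary iodide gives salt 8, whose acidic α-proton is removed by hydroxide to give the α-alkylated stabilised ylide.

**Step 6**
Reactants: 10 3-[(tert-butyldimethylsilyl)oxy]propanal; 11 ethyl propiolate
Product: 14 ethyl (2Z)-2-[(1R)-3-[(tert-butyldimethylsilyl)oxy]-1-hydroxypropyl]-3-iodoprop-2-enoate, via silyl allenoate 12 (not isolated), via TMS ether 13 (not isolated)
Conditions: TMSI, chiral oxazaborolidinium triflimide (20 mol%), CH2Cl2, −78 °C; 1 M HCl work-up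
Reagents that add atoms: iodotrimethylsilane, C[Si](C)(C)I (iodine; silicon stays only in 12 and 13)
Why: TMSI adds to the propiolate to give β-iodo silyl allenoate 12, which attacks the catalyst-bound aldehyde in a Mukaiyama-aldol-type step (asymmetric β-iodo Morita–Baylis–Hillman coupling); Si-face attack under catalyst control sets the (R)-carbinol, and approach of the aldehyde anti to iodine places iodine cis to the ester (Z).

**Step 7**
Reactants: 14 β-iodo adduct
Product: 15 ethyl (2Z)-2-[(1R)-1,3-bis[(tert-butyldimethylsilyl)oxy]propyl]-3-iodoprop-2-enoate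
Conditions: TBSOTf, 2,6-lutidine, CH2Cl2, −78 to 0 °C
Reagents that add atoms: tert-butyldimethylsilyl triflate, CC(C)(C)[Si](C)(C)OS(=O)(=O)C(F)(F)F
Why: The silyl triflate silylates the hindered secondary allylic alcohol without epimerisation (silyl ether protection).

**Step 8**
Reactants: 15 bis-silyl ester
Product: 16 (2E)-2-[(1R)-1,3-bis[(tert-butyldimethylsilyl)oxy]propyl]-3-iodoprop-2-en-1-ol (iodine cis to CH2OH)
Conditions: DIBAL-H (2.5 equiv), CH2Cl2, −78 °C; Rochelle salt
Reagents that add atoms: none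
Why: DIBAL-H reduces the enoate 1,2 to the allylic alcohol at low temperature and leaves the vinyl iodide and its geometry untouched (ester reduction).

**Step 9**
Reactants: 16 allylic alcohol
Product: 18 (1Z,3R)-3,5-bis[(tert-butyldimethylsilyl)oxy]-2-(chloromethyl)-1-iodopent-1-ene, via allylic mesylate 17 (not isolated)
Conditions: MsCl, 2,4,6-collidine, LiCl, DMF, 0 °C
Reagents that add atoms: lithium chloride, [Li+].[Cl-]; methanesulfonyl chloride, CS(=O)(=O)Cl (mesyl group stays only in 17)
Why: In-situ mesylation and SN2 displacement by chloride at the primary allylic carbon should give the chloride without allylic transposition (mesylate/chloride exchange).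

**Step 10**
Reactants: 18 bis-silyl allylic chloride
Product: 19 (3R,4Z)-3-[(tert-butyldimethylsilyl)oxy]-4-(chloromethyl)-5-iodopent-4-en-1-ol
Conditions: HF·pyridine, pyridine, THF, 0 °C
Reagents that add atoms: none
Why: Buffered HF·pyridine cleaves the unhindered primary TBS ether much faster than the hindered secondary allylic one (selective desilylation).

**Step 11**
Reactants: 19 primary alcohol
Product: 20 (3R,4Z)-3-[(tert-butyldimethylsilyl)oxy]-4-(chloromethyl)-5-iodopent-4-enal
Conditions: Dess–Martin periodinane, CH2Cl2, 0 °C to rt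
Reagents that add atoms: none
Why: Dess–Martin oxidation gives the β-silyloxy aldehyde under mild, non-basic conditions that avoid β-elimination.

**Step 12**
Reactants: 20 aldehyde; 9 α-homofarnesyl ylide
Product: 21 ethyl (2E,5E,9E)-2-[(3R,4Z)-3-[(tert-butyldimethylsilyl)oxy]-4-(chloromethyl)-5-iodopent-4-en-1-ylidene]-6,10,14-trimethylpentadeca-5,9,13-trienoate
Conditions: CH2Cl2, rt
Reagents that add atoms: none
Why: α-Alkyl stabilised ylides give the E-trisubstituted enoate (ester trans to the new chain, Wittig olefination), and at room temperature olefination should outpace C-alkylation of the ylide by the allylic chloride.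

**Step 13**
Reactants: 21 enoate
Product: 22 (2E,5E,9E)-2-[(3R,4Z)-3-[(tert-butyldimethylsilyl)oxy]-4-(chloromethyl)-5-iodopent-4-en-1-ylidene]-6,10,14-trimethylpentadeca-5,9,13-trien-1-ol
Conditions: DIBAL-H (2.5 equiv), CH2Cl2, −78 °C; Rochelle salt
Reagents that add atoms: none
Why: DIBAL-H reduces the enoate to the allylic alcohol with retention of olefin geometry; the allylic chloride and vinyl iodide are inert at −78 °C (ester reduction).

**Step 14**
Reactants: 22 allylic alcohol
Product: 23 (1Z,3R,5E,9E,13E)-3-[(tert-butyldimethylsilyl)oxy]-6-{[(tert-butyldimethylsilyl)oxy]methyl}-2-(chloromethyl)-1-iodo-10,14,18-trimethylnonadeca-1,5,9,13,17-pentaene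
Conditions: TBSOTf, 2,6-lutidine, CH2Cl2, −78 °C
Reagents that add atoms: tert-butyldimethylsilyl triflate, CC(C)(C)[Si](C)(C)OS(=O)(=O)C(F)(F)F
Why: Silylation removes the only acidic proton before the organolithium step, under conditions that do not touch the allylic chloride (silyl ether protection).

**Step 15**
Reactants: 23 vinyl iodide/allylic chloride; 24 carbon dioxide
Product: 27 4-[(1R,3E,7E,11E)-1-[(tert-butyldimethylsilyl)oxy]-4-{[(tert-butyldimethylsilyl)oxy]methyl}-8,12,16-trimethylheptadeca-3,7,11,15-tetraen-1-yl]furan-2(5H)-one, via alkenyllithium 25 (not isolated), via lithium carboxylate 26 (not isolated)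
Conditions: t-BuLi (2.05 equiv), Et2O, −78 °C; excess dry CO2, −78 °C to rt; then DMF, 45 °C; aq. NH4Cl
Reagents that add atoms: tert-butyllithium, [Li]C(C)(C)C (lithium stays only in 25 and 26)
Why: Iodine–lithium exchange at the C(sp2)–I bond proceeds with retention, so alkenyllithium 25 carries lithium cis to CH2Cl and trans to the silyloxy carbinol (no 1,4-retro-Brook shift is possible and there is no β-leaving group), and CO2 then forms the C3–C2 bond to give the lithium (Z)-4-chloro-2-enoate 26. On warming with DMF the carboxylate oxygen displaces the cis allylic chloride and forms the C5–O1 bond, so the sequence is a formal (3+2) annulation of a vinyl anion/allyl cation synthon with CO2. The closest known reaction types are the carboxylation of alkenyllithiums made from vinyl iodides and the lactonisation of (Z)-γ-halo-α,β-unsaturated carboxylates to butenolides. The furanone ring closes in a 5-exo-tet SN2 mode. No stereocentre is formed, and the (R)-carbinol, held as a silyl ether away from the carbanion, is not affected. The step needs exchange at iodine in preference to attack on the allylic chloride, which the far faster I/Li exchange at −78 °C with two equivalents of t-BuLi should secure, and it needs the Z geometry from step 6, which holds the carboxylate and CH2Cl on the same side.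

**Step 16**
Reactants: 27 bis-silyl butenolide
Product: 28 Hippolide C, 4-[(1R,3E,7E,11E)-1-hydroxy-4-(hydroxymethyl)-8,12,16-trimethylheptadeca-3,7,11,15-tetraen-1-yl]furan-2(5H)-one
Conditions: HF·pyridine, THF, 0 °C to rt
Reagents that add atoms: none
Why: HF·pyridine removes both TBS ethers under mildly acidic conditions that the butenolide and the polyene tolerate (global desilylation).

**Compound list**

1 | (2E,6E)-farnesol | CC(C)=CCC/C(C)=C/CC/C(C)=C/CO | starting material
2 | (2E,6E)-farnesal | CC(C)=CCC/C(C)=C/CC/C(C)=C/C=O | intermediate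
3 | (3E,7E)-4,8,12-trimethyltrideca-1,3,7,11-tetraene | CC(C)=CCC/C(C)=C/CC/C(C)=C/C=C | intermediate
4 | 9-[(3E,7E)-4,8,12-trimethyltrideca-3,7,11-trien-1-yl]-9-borabicyclo[3.3.1]nonane | CC(C)=CCC/C(C)=C/CC/C(C)=C/CCB1C2CCCC1CCC2 | intermediate
5 | (3E,7E)-4,8,12-trimethyltrideca-3,7,11-trien-1-ol (homofarnesol) | CC(C)=CCC/C(C)=C/CC/C(C)=C/CCO | intermediate
6 | (3E,7E)-1-iodo-4,8,12-trimethyltrideca-3,7,11-triene | CC(C)=CCC/C(C)=C/CC/C(C)=C/CCI | intermediate
7 | ethyl (triphenylphosphoranylidene)acetate | CCOC(=O)C=P(c1ccccc1)(c1ccccc1)c1ccccc1 | starting material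
8 | [(5E,9E)-1-ethoxy-6,10,14-trimethyl-1-oxopentadeca-5,9,13-trien-2-yl]triphenylphosphonium iodide | CC(C)=CCC/C(C)=C/CC/C(C)=C/CCC(C(=O)OCC)[P+](c1ccccc1)(c1ccccc1)c1ccccc1.[I-] | intermediate
9 | ethyl (5E,9E)-6,10,14-trimethyl-2-(triphenylphosphoranylidene)pentadeca-5,9,13-trienoate | CC(C)=CCC/C(C)=C/CC/C(C)=C/CCC(C(=O)OCC)=P(c1ccccc1)(c1ccccc1)c1ccccc1 | intermediate
10 | 3-[(tert-butyldimethylsilyl)oxy]propanal | CC(C)(C)[Si](C)(C)OCCC=O | starting material
11 | ethyl propiolate | C#CC(=O)OCC | starting material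
12 | [(1-ethoxy-3-iodopropa-1,2-dien-1-yl)oxy]trimethylsilane | CCOC(O[Si](C)(C)C)=C=CI | intermediate
13 | ethyl (2Z)-2-[(1R)-3-[(tert-butyldimethylsilyl)oxy]-1-[(trimethylsilyl)oxy]propyl]-3-iodoprop-2-enoate | CC(C)(C)[Si](C)(C)OCC[C@@H](O[Si](C)(C)C)/C(C(=O)OCC)=C/I | intermediate
14 | ethyl (2Z)-2-[(1R)-3-[(tert-butyldimethylsilyl)oxy]-1-hydroxypropyl]-3-iodoprop-2-enoate | CC(C)(C)[Si](C)(C)OCC[C@@H](O)/C(C(=O)OCC)=C/I | intermediate
15 | ethyl (2Z)-2-[(1R)-1,3-bis[(tert-butyldimethylsilyl)oxy]propyl]-3-iodoprop-2-enoate | CC(C)(C)[Si](C)(C)OCC[C@@H](O[Si](C)(C)C(C)(C)C)/C(C(=O)OCC)=C/I | intermediate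
16 | (2E)-2-[(1R)-1,3-bis[(tert-butyldimethylsilyl)oxy]propyl]-3-iodoprop-2-en-1-ol | CC(C)(C)[Si](C)(C)OCC[C@@H](O[Si](C)(C)C(C)(C)C)/C(CO)=C/I | intermediate
17 | (2E)-2-[(1R)-1,3-bis[(tert-butyldimethylsilyl)oxy]propyl]-3-iodoprop-2-en-1-yl methanesulfonate | CC(C)(C)[Si](C)(C)OCC[C@@H](O[Si](C)(C)C(C)(C)C)/C(COS(C)(=O)=O)=C/I | intermediate
18 | (1Z,3R)-3,5-bis[(tert-butyldimethylsilyl)oxy]-2-(chloromethyl)-1-iodopent-1-ene | CC(C)(C)[Si](C)(C)OCC[C@@H](O[Si](C)(C)C(C)(C)C)/C(CCl)=C/I | intermediate
19 | (3R,4Z)-3-[(tert-butyldimethylsilyl)oxy]-4-(chloromethyl)-5-iodopent-4-en-1-ol | OCC[C@@H](O[Si](C)(C)C(C)(C)C)/C(CCl)=C/I | intermediate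
20 | (3R,4Z)-3-[(tert-butyldimethylsilyl)oxy]-4-(chloromethyl)-5-iodopent-4-enal | O=CC[C@@H](O[Si](C)(C)C(C)(C)C)/C(CCl)=C/I | intermediate
21 | ethyl (2E,5E,9E)-2-[(3R,4Z)-3-[(tert-butyldimethylsilyl)oxy]-4-(chloromethyl)-5-iodopent-4-en-1-ylidene]-6,10,14-trimethylpentadeca-5,9,13-trienoate | CC(C)=CCC/C(C)=C/CC/C(C)=C/CC/C(=C\C[C@@H](O[Si](C)(C)C(C)(C)C)/C(CCl)=C/I)C(=O)OCC | intermediate
22 | (2E,5E,9E)-2-[(3R,4Z)-3-[(tert-butyldimethylsilyl)oxy]-4-(chloromethyl)-5-iodopent-4-en-1-ylidene]-6,10,14-trimethylpentadeca-5,9,13-trien-1-ol | CC(C)=CCC/C(C)=C/CC/C(C)=C/CC/C(=C\C[C@@H](O[Si](C)(C)C(C)(C)C)/C(CCl)=C/I)CO | intermediate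
23 | (1Z,3R,5E,9E,13E)-3-[(tert-butyldimethylsilyl)oxy]-6-{[(tert-butyldimethylsilyl)oxy]methyl}-2-(chloromethyl)-1-iodo-10,14,18-trimethylnonadeca-1,5,9,13,17-pentaene | CC(C)=CCC/C(C)=C/CC/C(C)=C/CC/C(=C\C[C@@H](O[Si](C)(C)C(C)(C)C)/C(CCl)=C/I)CO[Si](C)(C)C(C)(C)C | intermediate
24 | carbon dioxide | O=C=O | starting material
25 | alkenyllithium from 23 (lithium in place of iodine, Z) | CC(C)=CCC/C(C)=C/CC/C(C)=C/CC/C(=C\C[C@@H](O[Si](C)(C)C(C)(C)C)/C(CCl)=C/[Li])CO[Si](C)(C)C(C)(C)C | intermediate
26 | lithium (2Z,4R,6E,10E,14E)-4-[(tert-butyldimethylsilyl)oxy]-7-{[(tert-butyldimethylsilyl)oxy]methyl}-3-(chloromethyl)-11,15,19-trimethylicosa-2,6,10,14,18-pentaenoate | CC(C)=CCC/C(C)=C/CC/C(C)=C/CC/C(=C\C[C@@H](O[Si](C)(C)C(C)(C)C)/C(CCl)=C/C(=O)[O-])CO[Si](C)(C)C(C)(C)C.[Li+] | intermediate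
27 | 4-[(1R,3E,7E,11E)-1-[(tert-butyldimethylsilyl)oxy]-4-{[(tert-butyldimethylsilyl)oxy]methyl}-8,12,16-trimethylheptadeca-3,7,11,15-tetraen-1-yl]furan-2(5H)-one | CC(C)=CCC/C(C)=C/CC/C(C)=C/CC/C(=C\C[C@@H](O[Si](C)(C)C(C)(C)C)C1=CC(=O)OC1)CO[Si](C)(C)C(C)(C)C | intermediate
28 | Hippolide C | CC(C)=CCC/C(C)=C/CC/C(C)=C/CC/C(=C\C[C@@H](O)C1=CC(=O)OC1)CO | target

**Count**

Total steps: 16. Longest linear sequence: 11 steps (steps 6–16, from 10 and 11); the chain branch (steps 1–5) enters at step 12.

**Steps most likely to fail**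

Step 15. t-BuLi may attack the allylic C–Cl bond (substitution or coupling) in competition with exchange, the alkenyllithium may be protonated before carboxylation, or O-alkylation by the aggregated lithium carboxylate may be sluggish. The fallback sets out from 23 and returns at 27. Displacement of the chloride with caesium acetate (DMF, 40 °C) should give allylic acetate F1. Methanolysis (K2CO3, MeOH, 0 °C) should give the (E)-γ-hydroxy vinyl iodide F2. Palladium-catalysed cyclocarbonylation (PdCl2(PPh3)2, CO 1 atm, Et3N, THF, 50 °C) should then close the butenolide 27 by capture of the acyl-palladium species by the cis hydroxyl.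

Step 6. The catalyst may discriminate poorly between the faces of the unbranched, Lewis-basic β-silyloxy aldehyde, or TMSI may cleave the primary silyl ether. The fallback sets out from 10 and 11 and returns at 14. The MgI2-mediated three-component coupling (MgI2, CH2Cl2, 0 °C) should give the racemic Z adduct F3. Dess–Martin oxidation should give the iodo enone ester F4. Corey–Bakshi–Shibata reduction ((S)-Me-CBS, catecholborane, toluene, −78 °C), with the alkenyl group as the large substituent, is expected to return the (R)-alcohol 14.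

Step 5. C-alkylation of the weakly nucleophilic stabilised ylide by the unactivated primary iodide may be slow, with E2 elimination to the conjugated diene on prolonged heating. The fallback sets out from 6 and returns at 21. The sodium salt of triethyl phosphonoacetate (NaH, DMF, 60 °C), a much stronger carbon nucleophile, should be alkylated by 6 to give phosphonate F5. Horner–Wadsworth–Emmons olefination of aldehyde 20 with F5 (NaH, THF, −78 to 0 °C) should give 21 after separation from any Z isomer.

**Further compounds**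

F1 | step 15 | (2E,3R,5E,9E,13E)-3-[(tert-butyldimethylsilyl)oxy]-6-{[(tert-butyldimethylsilyl)oxy]methyl}-2-(iodomethylidene)-10,14,18-trimethylnonadeca-5,9,13,17-tetraen-1-yl acetate (iodine cis to CH2OAc) | CC(C)=CCC/C(C)=C/CC/C(C)=C/CC/C(=C\C[C@@H](O[Si](C)(C)C(C)(C)C)/C(COC(C)=O)=C/I)CO[Si](C)(C)C(C)(C)C
F2 | step 15 | (2E,3R,5E,9E,13E)-3-[(tert-butyldimethylsilyl)oxy]-6-{[(tert-butyldimethylsilyl)oxy]methyl}-2-(iodomethylidene)-10,14,18-trimethylnonadeca-5,9,13,17-tetraen-1-ol (iodine cis to CH2OH) | CC(C)=CCC/C(C)=C/CC/C(C)=C/CC/C(=C\C[C@@H](O[Si](C)(C)C(C)(C)C)/C(CO)=C/I)CO[Si](C)(C)C(C)(C)C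
F3 | step 6 | racemic ethyl (2Z)-2-[3-[(tert-butyldimethylsilyl)oxy]-1-hydroxypropyl]-3-iodoprop-2-enoate | CC(C)(C)[Si](C)(C)OCCC(O)/C(C(=O)OCC)=C/I
F4 | step 6 | ethyl (2Z)-2-[3-[(tert-butyldimethylsilyl)oxy]propanoyl]-3-iodoprop-2-enoate | CC(C)(C)[Si](C)(C)OCCC(=O)/C(C(=O)OCC)=C/I
F5 | step 5 | ethyl (5E,9E)-2-(diethoxyphosphoryl)-6,10,14-trimethylpentadeca-5,9,13-trienoate | CC(C)=CCC/C(C)=C/CC/C(C)=C/CCC(C(=O)OCC)P(=O)(OCC)OCC
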